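## Structural features

The target is a flavan-3-ol. Ring A (the benzo ring, C4a–C8a) is fused to the dihydropyran ring C (O1, C2, C3, C4); ring B, a 4-hydroxy-3,5-dimethoxyphenyl group, sits on C2, and C3 carries a free secondary hydroxyl. Ring A is 1,2,3,5-tetrasubstituted: O1 at C8a, the C4 methylene at C4a, a methoxy group at C7, and at C5 a two-carbon chain to a 3-hydroxyphenyl ring (ring D), which makes a bibenzyl unit. The only stereocentres, C2 (R) and C3 (S), are adjacent and trans on ring C. In a 1,3-diarylpropane-1,2-diol that lacks only the O1–C8a bond, this corresponds to the anti (1R,2S) relation. The fragile element is the C2–O1 bond: it is benzylic and para to the ring B oxygen, so acid opens it to a quinone-methide-like cation and scrambles C2. The difficulty is therefore to fix the trans relation and the absolute configuration without passing through a C2 cation, while telling three phenolic oxygens apart from the methylated C7 oxygen. The key step uses the fact that O1 is an aryl ether oxygen of ring A: ring C is closed at O1–C8a by palladium-catalysed O-arylation of the C2 hydroxyl with a C8a triflate, after C2 and C3 have been set in an open chain.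

## Logic of the disconnections

**23 to 22.** The three O–CH2Ph bonds are cut (ring B oxygen, ring D oxygen, C3 oxygen). All three hydroxyls must be masked through the organometallic steps and the basic ring closure, and one hydrogenolysis frees them under neutral conditions that do not ionise C2–O1. The end game becomes a single step with no acid or fluoride on the finished flavan. The forward step must stop short of cleaving the C2–O1 bond.

**22 to 21 (key disconnection).** The O1–C8a bond is cut, opening ring C. It is the one ring C bond whose formation leaves C2–O, C3–O and every bond at the two stereocentres untouched. The ring problem becomes an acyclic 1,2-anti problem: 21 carries the C8a oxygen as a triflate, a free C2 hydroxyl and a benzyl ether on the C3 oxygen. The forward step needs C–O reductive elimination to outrun beta-hydride loss, and the C3 oxygen must stay blocked. A benzyl ether is chosen over a silyl ether because a silyl group can migrate to the neighbouring C2 alkoxide under base and so permit five-ring closure.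

**21 to 20.** The C2–H bond is cut (carbinol back to ketone). With a benzyloxy group at C3, hydride addition through a metal chelate gives the anti relation. Addition of an aryl nucleophile to the corresponding aldehyde would give syn under chelation and only moderate anti selectivity without it. C2 is thus reduced to substrate control from C3. The forward step needs a mild, chelating hydride donor that tolerates the triflate.

**20 to 16 and 19 (19 from 18, 18 from 17).** The bond between C2 and ring B is cut. Ring B joins the C2–C3–C4–ring A unit convergently at the acyl oxidation level, by a single addition. Ring B arrives as a simple aryl bromide that is protected once. The organomagnesium must not attack the aryl triflate or enolise C3.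

**16 to 15, then to 13 and 10 (13 from 11 and 12).** The C3–C4 bond and the N-acyl bond to the auxiliary are cut. C3 is an alpha-oxygenated carbonyl carbon, so it can be set by face-selective alkylation of a chiral glycolate enolate with the ring A benzylic electrophile. The benzyl ether carried by that enolate is the group needed on the C3 oxygen in 21 and 22. Absolute configuration comes from a recoverable auxiliary; C2, C3 and the C3 oxygen all come from 12. The forward step is an SN2 reaction at a di-ortho-substituted benzylic bromide, which must be faster than decomposition of the enolate.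

**10 to 9 to 8 to 7.** The C4–Br bond, the two C4–H bonds (ester oxidation level) and the O–S bond of the triflate are cut. C4 is the ester carbon of the ring A building block. The triflate is installed before the reduction, so the C8a oxygen needs no second protecting group and the benzylic bromide is deactivated against ionisation. It also avoids a late sulfonylation of a phenol beside a secondary alcohol. Every reagent from step 6 to step 13 must then tolerate an aryl triflate.

**7 to 6, then to 3 and 4; 3 to 2 to 1.** The benzylic CH2–CH2 bond of the bibenzyl and the O–C bonds of the methyl ether and the acetal are cut. The C5 chain grows from the aryl methyl group of 1, which the ortho ester acidifies. The substitution pattern of ring A and the distinction between the C7 and C8a oxygens are taken from 1, whose 2-hydroxyl is hydrogen-bonded and whose 4-hydroxyl is free. The lateral lithiation needs a substrate without an acidic hydroxyl, hence the temporary acetal in 3.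

## Other disconnections considered

**Alternative 1:** The cut lies inside ring A. The C4a–C5 bond is traced back to the open-chain diketo-dioxinone A2. Aldol attack of its dioxinone alpha-carbon on the distal ketone, then dehydration and enolisation, would give the resorcylate acetonide A1.
- In its favour: ring A would be formed with its two oxygens already told apart (the future C8a oxygen in the acetonide, the future C7 oxygen free) and with the bibenzyl chain in place. Neither the selective methylation of step 1, the acetal of steps 2 and 4, nor the lateral lithiation of step 3 would be needed. On regiochemical and protecting-group hygiene it is the better plan.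
- Against it: commercial 1 already supplies ring A. A2 needs two successive Claisen-type acylations of a dioxinone dienolate and can close to a pyranone instead. A1 would still need O-methylation and methanolysis to reach the stage of 7.
- Comparison: structurally it delivers only ring A and leaves ring C and both stereocentres to the chemistry of steps 5–15. Mechanistically the aldol–aromatisation is at least as reliable as a toluate anion alkylation. In step count it would be expected to cost about two operations more than the four from 1 to 7.

**Alternative 2:** O1–C2 and C3–C4 are cut together. The salicyl alcohol A4 (one hydride reduction from 7) would lose water under a chiral phosphoric acid to give an ortho-quinone methide. This would add across the (E)-styrylboronate A5 to give the 2,3-trans 3-boryl chroman A3, and oxidation of C–B with retention would give the C3 hydroxyl. A3 is correctly labelled (2S,3S), not (2R,3S): boron ranks below carbon, so the descriptor at C2 changes although the spatial arrangement is that of the target.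
- In its favour: ring C, both stereocentres and the trans relation (from the E geometry) would come from one catalytic step. The whole synthesis would be expected to need eight or nine steps against fifteen, so it is clearly the better plan in step economy, and it needs no auxiliary.
- Against it: the quinone methide from A4 is unsubstituted at C4, so it would be short-lived and prone to oligomerise or react without the catalyst. Both new stereocentres lie on the dienophile, so the acid must control which face of A5 meets a flat, achiral heterodiene. The alkenylboronate is a deactivated two-electron partner. A3 keeps a free para-hydroxyl on ring B, so the same acid could reopen C2–O1 through a para-quinone methide and erode both the trans relation and the enantiomeric purity.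
- Comparison: it forms two bonds and two stereocentres where the chosen plan forms one bond and none. Its stereocontrol rests on a non-covalent catalyst–substrate assembly of uncertain fidelity for this substrate class. The chosen plan takes C3 from a covalent auxiliary and C2 from a chelate and then leaves both alone. The chosen plan is preferred only because configuration is the crux of this target.

**Alternative 3:** The C4–C4a bond is cut. The epoxy aryl ether A7, with C2 and C3 already set, would cyclise in hexafluoroisopropanol or with Sc(OTf)3 by attack of ring A on the terminal epoxide carbon (6-endo), giving the flavan-3-ol A6 with a free C3 hydroxyl.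
- In its favour: the closure touches neither stereocentre, so on stereochemical fidelity of the ring-forming step it is the equal of the chosen plan. It is metal-free, and the C3 hydroxyl needs no protecting group, which is a point where it is better.
- Against it: ring A offers two nucleophilic carbons ortho to O1. C4a is para to the methoxy group but flanked by the C5 chain; C8 lies between the two oxygens and is unhindered. Only C4a leads to the target, so regiochemistry is not fixed by the substrate, whereas the chosen plan inherits it from 1. The acid-promoted closure runs with the labile C2–O1 ether already in place, which is why ring B must be deactivated as a mesylate, and that mesylate then needs a separate and fairly harsh removal. Making the C2–O aryl ether of A7 with defined configuration carries its own risk of ionisation.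
- Comparison: the step count would be comparable. The mechanism is cationic and substrate-controlled in regiochemistry, where the chosen plan is organometallic with regiochemistry fixed by the position of the triflate.

Key step: step 14

Remark on the chemistry: the C3 oxygen is carried as a benzyl ether and the C8a oxygen is triflated early. These are changes of protecting group and of the steps before the key step only; the bond formed in step 14 and the carbon skeletons of 21 and 22 are unchanged. LiN(iPr)2, NaN(SiMe3)2 and Zn(BH4)2 are assumed to be used as stock solutions.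

## Route

Step 1
Reactants: 1 methyl orsellinate (methyl 2,4-dihydroxy-6-methylbenzoate)
Product: 2 methyl 2-hydroxy-4-methoxy-6-methylbenzoate
Conditions: MeI (1.05 equiv), K2CO3 (1.1 equiv), acetone, 20 → 40 °C
Reagents that add atoms: iodomethane, CI
Why: Williamson ether synthesis; the 2-hydroxyl is held in a hydrogen bond to the ester carbonyl and is less acidic and less nucleophilic than the 4-hydroxyl, so one equivalent of MeI should methylate the future C7 oxygen selectively.

Step 2
Reactants: 2 methyl 2-hydroxy-4-methoxy-6-methylbenzoate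
Product: 3 methyl 4-methoxy-2-(methoxymethoxy)-6-methylbenzoate
Conditions: MOMCl (1.5 equiv), i-Pr2NEt (2 equiv), CH2Cl2, 0 °C → reflux
Reagents that add atoms: chloromethyl methyl ether, COCCl
Why: O-alkylation of the chelated phenol with a reactive alpha-chloro ether; the acetal removes the acidic proton before the strong-base step and is later cleaved by acid without touching the ester or the benzyl ether.

Step 3
Reactants: 3 methyl 4-methoxy-2-(methoxymethoxy)-6-methylbenzoate; 4 3-(benzyloxy)benzyl bromide
Product: 6 methyl 2-{2-[3-(benzyloxy)phenyl]ethyl}-4-methoxy-6-(methoxymethoxy)benzoate, via benzylic lithium species 5 (not isolated)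
Conditions: LiN(iPr)2 (1.15 equiv), THF, −78 °C; then 4 (1.1 equiv), −78 → −40 °C
Reagents that add atoms: none
Why: Lateral lithiation of an ortho-toluate; the ester acidifies the ortho methyl group and the benzylic anion 5, a vinylogous ester enolate, is C-alkylated by the benzylic bromide in an SN2 reaction, forming the CH2–CH2 link of the bibenzyl, while low temperature and the flanking alkoxy groups suppress self-condensation.

Step 4
Reactants: 6 methyl 2-{2-[3-(benzyloxy)phenyl]ethyl}-4-methoxy-6-(methoxymethoxy)benzoate
Product: 7 methyl 2-{2-[3-(benzyloxy)phenyl]ethyl}-6-hydroxy-4-methoxybenzoate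
Conditions: HCl (3 M aq., cat.), MeOH, 50 °C
Reagents that add atoms: none
Why: Acid-catalysed acetal methanolysis removes the methoxymethyl group; the benzyl aryl ether, the methyl ethers and the methyl ester (in methanol) are stable under these conditions.

Step 5
Reactants: 7 methyl 2-{2-[3-(benzyloxy)phenyl]ethyl}-6-hydroxy-4-methoxybenzoate
Product: 8 methyl 2-{2-[3-(benzyloxy)phenyl]ethyl}-4-methoxy-6-{[(trifluoromethyl)sulfonyl]oxy}benzoate
Conditions: Tf2O (1.2 equiv), pyridine (3 equiv), CH2Cl2, 0 °C
Reagents that add atoms: trifluoromethanesulfonic anhydride, O=S(=O)(OS(=O)(=O)C(F)(F)F)C(F)(F)F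
Why: O-sulfonylation of the only free phenol; the triflate protects the C8a oxygen through steps 6–13, is the leaving group of the key step, and its electron withdrawal should stabilise the benzylic bromide made in step 7.

Step 6
Reactants: 8 methyl 2-{2-[3-(benzyloxy)phenyl]ethyl}-4-methoxy-6-{[(trifluoromethyl)sulfonyl]oxy}benzoate
Product: 9 (2-{2-[3-(benzyloxy)phenyl]ethyl}-4-methoxy-6-{[(trifluoromethyl)sulfonyl]oxy}phenyl)methanol
Conditions: i-Bu2AlH (2.5 equiv), CH2Cl2, −78 → 0 °C; aq. potassium sodium tartrate
Reagents that add atoms: none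
Why: Ester-to-alcohol reduction with an electrophilic aluminium hydride, which reduces hindered benzoates and should leave the aryl triflate and the benzyl ether intact; LiAlH4 is avoided because it can cleave the S–O bond.

Step 7
Reactants: 9 (2-{2-[3-(benzyloxy)phenyl]ethyl}-4-methoxy-6-{[(trifluoromethyl)sulfonyl]oxy}phenyl)methanol
Product: 10 2-(bromomethyl)-3-{2-[3-(benzyloxy)phenyl]ethyl}-5-methoxyphenyl trifluoromethanesulfonate
Conditions: CBr4 (1.3 equiv), PPh3 (1.3 equiv), CH2Cl2, 0 °C
Reagents that add atoms: carbon tetrabromide, BrC(Br)(Br)Br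
Why: Appel reaction under neutral conditions converts the benzylic alcohol into the bromide; the ortho triflate tempers the para-methoxy activation enough for the bromide to be handled and used directly.

Step 8
Reactants: 11 (R)-4-benzyl-1,3-oxazolidin-2-one; 12 (benzyloxy)acetyl chloride
Product: 13 (R)-4-benzyl-3-[(benzyloxy)acetyl]-1,3-oxazolidin-2-one
Conditions: n-BuLi (1.0 equiv), THF, −78 °C; then 12, −78 → 0 °C
Reagents that add atoms: none
Why: N-acylation of the lithiated oxazolidinone with an acid chloride, the standard preparation of an Evans glycolate imide.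

Step 9
Reactants: 13 (R)-4-benzyl-3-[(benzyloxy)acetyl]-1,3-oxazolidin-2-one (1.5 equiv); 10 2-(bromomethyl)-3-{2-[3-(benzyloxy)phenyl]ethyl}-5-methoxyphenyl trifluoromethanesulfonate
Product: 15 (R)-4-benzyl-3-[(2S)-2-(benzyloxy)-3-(2-{2-[3-(benzyloxy)phenyl]ethyl}-4-methoxy-6-{[(trifluoromethyl)sulfonyl]oxy}phenyl)propanoyl]-1,3-oxazolidin-2-one, via sodium Z-enolate 14 (not isolated)
Conditions: NaN(SiMe3)2 (1.4 equiv), THF, −78 °C; then 10 (1.0 equiv), −78 → −45 °C
Reagents that add atoms: none
Why: Evans asymmetric alkylation of a glycolate imide; the chelated sodium Z-enolate 14 is attacked by the benzylic bromide on the face opposite the auxiliary benzyl group, which with the (R)-auxiliary sets C3 as (S), and the base is kept below the amount of 13 so that no free amide can metalate the ring position between the triflate and the methoxy group.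

Step 10
Reactants: 15 (R)-4-benzyl-3-[(2S)-2-(benzyloxy)-3-(2-{2-[3-(benzyloxy)phenyl]ethyl}-4-methoxy-6-{[(trifluoromethyl)sulfonyl]oxy}phenyl)propanoyl]-1,3-oxazolidin-2-one
Product: 16 (2S)-2-(benzyloxy)-3-(2-{2-[3-(benzyloxy)phenyl]ethyl}-4-methoxy-6-{[(trifluoromethyl)sulfonyl]oxy}phenyl)-N-methoxy-N-methylpropanamide
Conditions: MeONHMe·HCl (3 equiv), AlMe3 (3 equiv), CH2Cl2, −15 → 20 °C
Reagents that add atoms: N,O-dimethylhydroxylamine hydrochloride, CNOC.Cl
Why: Aluminium-amide transamination of the imide to the Weinreb amide; coordination of aluminium between the exocyclic carbonyl and the alpha-benzyloxy oxygen should direct attack to the acyl carbon, the auxiliary is released for recovery, and C3 is not epimerised under these non-basic conditions.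

Step 11
Reactants: 17 4-bromo-2,6-dimethoxyphenol
Product: 18 2-(benzyloxy)-5-bromo-1,3-dimethoxybenzene
Conditions: BnBr (1.1 equiv), K2CO3 (1.5 equiv), DMF, 20 °C
Reagents that add atoms: benzyl bromide, BrCc1ccccc1
Why: Williamson benzylation of the hindered phenol; the benzyl ether survives Grignard formation and is removed in the final hydrogenolysis.

Step 12
Reactants: 18 2-(benzyloxy)-5-bromo-1,3-dimethoxybenzene; 16 (2S)-2-(benzyloxy)-3-(2-{2-[3-(benzyloxy)phenyl]ethyl}-4-methoxy-6-{[(trifluoromethyl)sulfonyl]oxy}phenyl)-N-methoxy-N-methylpropanamide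
Product: 20 (2S)-2-(benzyloxy)-1-[4-(benzyloxy)-3,5-dimethoxyphenyl]-3-(2-{2-[3-(benzyloxy)phenyl]ethyl}-4-methoxy-6-{[(trifluoromethyl)sulfonyl]oxy}phenyl)propan-1-one, via arylmagnesium bromide 19 (not isolated)
Conditions: Mg (1.6 equiv), I2 (cat.), THF, 50 °C; then add to 16, THF, −20 → 0 °C; aq. NH4Cl
Reagents that add atoms: none
Why: Weinreb ketone synthesis; the aryl Grignard reagent 19 adds once to the amide to give a stable magnesium chelate that releases the ketone only on work-up, and at or below 0 °C without a transition metal it should leave the aryl triflate alone and not enolise C3.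

Step 13
Reactants: 20 (2S)-2-(benzyloxy)-1-[4-(benzyloxy)-3,5-dimethoxyphenyl]-3-(2-{2-[3-(benzyloxy)phenyl]ethyl}-4-methoxy-6-{[(trifluoromethyl)sulfonyl]oxy}phenyl)propan-1-one
Product: 21 (1R,2S)-2-(benzyloxy)-1-[4-(benzyloxy)-3,5-dimethoxyphenyl]-3-(2-{2-[3-(benzyloxy)phenyl]ethyl}-4-methoxy-6-{[(trifluoromethyl)sulfonyl]oxy}phenyl)propan-1-ol (1,2-anti)
Conditions: Zn(BH4)2 (0.5 M in Et2O, 1.5 equiv), Et2O/CH2Cl2, −30 → 0 °C
Reagents that add atoms: none
Why: Chelation-controlled (Cram chelate) reduction; zinc bridges the ketone oxygen and the alpha-benzyloxy oxygen, and hydride adds to the face of the five-membered chelate that carries the C3 hydrogen and not the arylmethyl group, which sets C2 as (R), anti to the C3 oxygen, while the triflate and benzyl ethers are inert to this mild hydride.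

Step 14
Reactants: 21 (1R,2S)-2-(benzyloxy)-1-[4-(benzyloxy)-3,5-dimethoxyphenyl]-3-(2-{2-[3-(benzyloxy)phenyl]ethyl}-4-methoxy-6-{[(trifluoromethyl)sulfonyl]oxy}phenyl)propan-1-ol
Product: 22 (2R,3S)-3-(benzyloxy)-2-[4-(benzyloxy)-3,5-dimethoxyphenyl]-5-{2-[3-(benzyloxy)phenyl]ethyl}-7-methoxy-3,4-dihydro-2H-chromene
Conditions: Pd(OAc)2 (5 mol %), rac-2-(di-tert-butylphosphino)-1,1'-binaphthyl (7.5 mol %), Cs2CO3 (1.5 equiv), toluene, 80 °C
Reagents that add atoms: none
Why: Pd(OAc)2 is reduced in the flask to zerovalent palladium, which inserts into the C8a–OTf bond; carbonate deprotonates the coordinated C2 hydroxyl, the alkoxide displaces triflate on divalent palladium to give a seven-membered aryl(alkoxo)palladacycle, and C–O reductive elimination forms O1–C8a. The closest known reaction type is the Buchwald–Hartwig-type intramolecular etherification of aryl halides and sulfonates with secondary alcohols. Ring C is closed as a six-membered ring in a 6-exo sense, the C2 oxygen replacing the exocyclic triflate at C8a with the whole C2–C3–C4 tether inside the new ring. No stereocentre is formed: neither the C2–O nor the C3–O bond is broken, so the anti relation of 21 becomes the 2,3-trans relation of 22 and no benzylic cation is involved. The step needs reductive elimination to win over beta-hydride loss from the C2 alkoxide, which would return ketone 20 and a reduced arene; the bulky, electron-rich di-tert-butylbiarylphosphine favours a monoligated intermediate that eliminates quickly. It also needs six-ring over five-ring closure, secured by the benzyl ether on the C3 oxygen, which cannot migrate to the C2 alkoxide under base. S–O cleavage of the triflate is held back by the non-polar solvent and the heterogeneous, weakly nucleophilic base.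

Step 15
Reactants: 22 (2R,3S)-3-(benzyloxy)-2-[4-(benzyloxy)-3,5-dimethoxyphenyl]-5-{2-[3-(benzyloxy)phenyl]ethyl}-7-methoxy-3,4-dihydro-2H-chromene
Product: 23 (2R,3S)-2-(4-hydroxy-3,5-dimethoxyphenyl)-5-[2-(3-hydroxyphenyl)ethyl]-7-methoxy-3,4-dihydro-2H-chromen-3-ol
Conditions: H2 (1 atm), Pd(OH)2/C (20 wt %), EtOAc/MeOH (1:1), 20 °C
Reagents that add atoms: none
Why: Catalytic hydrogenolysis cleaves the two aryl benzyl ethers and the C3 benzyl ether in one operation; the ring C2–O1 bond, although benzylic, is secondary and ring-bound and is generally spared in debenzylations of flavan-3-ols when the reaction is stopped at full conversion.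

## Compound list

1 | methyl orsellinate (methyl 2,4-dihydroxy-6-methylbenzoate) | COC(=O)c1c(C)cc(O)cc1O | starting material
2 | methyl 2-hydroxy-4-methoxy-6-methylbenzoate | COC(=O)c1c(C)cc(OC)cc1O | intermediate
3 | methyl 4-methoxy-2-(methoxymethoxy)-6-methylbenzoate | COC(=O)c1c(C)cc(OC)cc1OCOC | intermediate
4 | 3-(benzyloxy)benzyl bromide | BrCc1cccc(OCc2ccccc2)c1 | starting material
5 | [5-methoxy-2-(methoxycarbonyl)-3-(methoxymethoxy)phenyl]methyllithium (benzylic lithium species of 3) | [Li+].[CH2-]c1cc(OC)cc(OCOC)c1C(=O)OC | intermediate (not isolated)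
6 | methyl 2-{2-[3-(benzyloxy)phenyl]ethyl}-4-methoxy-6-(methoxymethoxy)benzoate | COC(=O)c1c(CCc2cccc(OCc3ccccc3)c2)cc(OC)cc1OCOC | intermediate
7 | methyl 2-{2-[3-(benzyloxy)phenyl]ethyl}-6-hydroxy-4-methoxybenzoate | COC(=O)c1c(CCc2cccc(OCc3ccccc3)c2)cc(OC)cc1O | intermediate
8 | methyl 2-{2-[3-(benzyloxy)phenyl]ethyl}-4-methoxy-6-{[(trifluoromethyl)sulfonyl]oxy}benzoate | COC(=O)c1c(CCc2cccc(OCc3ccccc3)c2)cc(OC)cc1OS(=O)(=O)C(F)(F)F | intermediate
9 | (2-{2-[3-(benzyloxy)phenyl]ethyl}-4-methoxy-6-{[(trifluoromethyl)sulfonyl]oxy}phenyl)methanol | OCc1c(CCc2cccc(OCc3ccccc3)c2)cc(OC)cc1OS(=O)(=O)C(F)(F)F | intermediate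
10 | 2-(bromomethyl)-3-{2-[3-(benzyloxy)phenyl]ethyl}-5-methoxyphenyl trifluoromethanesulfonate | BrCc1c(CCc2cccc(OCc3ccccc3)c2)cc(OC)cc1OS(=O)(=O)C(F)(F)F | intermediate
11 | (R)-4-benzyl-1,3-oxazolidin-2-one | O=C1OC[C@@H](Cc2ccccc2)N1 | starting material
12 | (benzyloxy)acetyl chloride | ClC(=O)COCc1ccccc1 | starting material
13 | (R)-4-benzyl-3-[(benzyloxy)acetyl]-1,3-oxazolidin-2-one | O=C1OC[C@@H](Cc2ccccc2)N1C(=O)COCc1ccccc1 | intermediate
14 | sodium Z-enolate of 13 | [Na+].[O-]/C(=C\OCc1ccccc1)N1[C@H](Cc2ccccc2)COC1=O | intermediate (not isolated)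
15 | (R)-4-benzyl-3-[(2S)-2-(benzyloxy)-3-(2-{2-[3-(benzyloxy)phenyl]ethyl}-4-methoxy-6-{[(trifluoromethyl)sulfonyl]oxy}phenyl)propanoyl]-1,3-oxazolidin-2-one | O=C1OC[C@@H](Cc2ccccc2)N1C(=O)[C@@H](OCc1ccccc1)Cc1c(OS(=O)(=O)C(F)(F)F)cc(OC)cc1CCc1cccc(OCc2ccccc2)c1 | intermediate
16 | (2S)-2-(benzyloxy)-3-(2-{2-[3-(benzyloxy)phenyl]ethyl}-4-methoxy-6-{[(trifluoromethyl)sulfonyl]oxy}phenyl)-N-methoxy-N-methylpropanamide | CON(C)C(=O)[C@@H](OCc1ccccc1)Cc1c(OS(=O)(=O)C(F)(F)F)cc(OC)cc1CCc1cccc(OCc2ccccc2)c1 | intermediate
17 | 4-bromo-2,6-dimethoxyphenol | COc1cc(Br)cc(OC)c1O | starting material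
18 | 2-(benzyloxy)-5-bromo-1,3-dimethoxybenzene | COc1cc(Br)cc(OC)c1OCc1ccccc1 | intermediate
19 | [4-(benzyloxy)-3,5-dimethoxyphenyl]magnesium bromide | COc1cc([Mg]Br)cc(OC)c1OCc1ccccc1 | intermediate (not isolated)
20 | (2S)-2-(benzyloxy)-1-[4-(benzyloxy)-3,5-dimethoxyphenyl]-3-(2-{2-[3-(benzyloxy)phenyl]ethyl}-4-methoxy-6-{[(trifluoromethyl)sulfonyl]oxy}phenyl)propan-1-one | O=C(c1cc(OC)c(OCc2ccccc2)c(OC)c1)[C@@H](OCc1ccccc1)Cc1c(OS(=O)(=O)C(F)(F)F)cc(OC)cc1CCc1cccc(OCc2ccccc2)c1 | intermediate
21 | (1R,2S)-2-(benzyloxy)-1-[4-(benzyloxy)-3,5-dimethoxyphenyl]-3-(2-{2-[3-(benzyloxy)phenyl]ethyl}-4-methoxy-6-{[(trifluoromethyl)sulfonyl]oxy}phenyl)propan-1-ol | O[C@H](c1cc(OC)c(OCc2ccccc2)c(OC)c1)[C@@H](OCc1ccccc1)Cc1c(OS(=O)(=O)C(F)(F)F)cc(OC)cc1CCc1cccc(OCc2ccccc2)c1 | intermediate (precursor of the key step)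
22 | (2R,3S)-3-(benzyloxy)-2-[4-(benzyloxy)-3,5-dimethoxyphenyl]-5-{2-[3-(benzyloxy)phenyl]ethyl}-7-methoxy-3,4-dihydro-2H-chromene | COc1cc(CCc2cccc(OCc3ccccc3)c2)c2c(c1)O[C@H](c1cc(OC)c(OCc3ccccc3)c(OC)c1)[C@@H](OCc1ccccc1)C2 | intermediate (product of the key step)
23 | (2R,3S)-2-(4-hydroxy-3,5-dimethoxyphenyl)-5-[2-(3-hydroxyphenyl)ethyl]-7-methoxy-3,4-dihydro-2H-chromen-3-ol | COc1cc(CCc2cccc(O)c2)c2c(c1)O[C@H](c1cc(OC)c(O)c(OC)c1)[C@@H](O)C2 | target

## Step count and least certain steps

Total: 15 steps. Longest linear sequence: 13 steps (1, 2, 3, 4, 5, 6, 7, 9, 10, 12, 13, 14, 15); steps 8 and 11 are single-step side branches.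

**Step 14 (key step).** Most likely failure: beta-hydride loss from the palladium alkoxide, which oxidises the C2 carbinol and reduces the arene, or S–O cleavage of the triflate by the base before oxidative addition. Both are plausible because the alkoxide is secondary and benzylic and the arene is electron-rich and ortho-substituted.
- Fallback, from 21 back to 22: Et4NOH (aq.) in dioxane at 20 °C would cleave the triflate to give 2-[(2S,3R)-2-(benzyloxy)-3-[4-(benzyloxy)-3,5-dimethoxyphenyl]-3-hydroxypropyl]-3-{2-[3-(benzyloxy)phenyl]ethyl}-5-methoxyphenol F1. Catalytic camphorsulfonic acid in CH2Cl2 at 0 °C would then ionise the benzylic carbinol, and capture of the ring B-stabilised cation by the C8a phenol would close ring C at O1–C2. The 2,3-trans isomer, with both ring C substituents equatorial, should be favoured, giving 22.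
- This gives up stereoretention for thermodynamic control and would need separation from any cis isomer.

**Step 9.** Most likely failure: slow SN2 displacement at the di-ortho-substituted benzylic bromide, so that the thermally fragile glycolate enolate decomposes before it is alkylated.
- Fallback, from 10 back to 16: C3 is set by electrophilic C–O bond formation on an enolate, so the hindered bromide meets only a small, robust ester enolate.
- The lithium enolate of tert-butyl acetate (LiN(iPr)2, THF, −78 °C) would be alkylated by 10 to give tert-butyl 3-(2-{2-[3-(benzyloxy)phenyl]ethyl}-4-methoxy-6-{[(trifluoromethyl)sulfonyl]oxy}phenyl)propanoate F2.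
- CF3CO2H in CH2Cl2 would give 3-(2-{2-[3-(benzyloxy)phenyl]ethyl}-4-methoxy-6-{[(trifluoromethyl)sulfonyl]oxy}phenyl)propanoic acid F3.
- Activation as the mixed pivalic anhydride (PivCl, Et3N, LiCl) and reaction with (S)-4-benzyl-1,3-oxazolidin-2-one would give (S)-4-benzyl-3-[3-(2-{2-[3-(benzyloxy)phenyl]ethyl}-4-methoxy-6-{[(trifluoromethyl)sulfonyl]oxy}phenyl)propanoyl]-1,3-oxazolidin-2-one F4.
- Evans hydroxylation of its sodium enolate (NaN(SiMe3)2, −78 °C, then 2-(phenylsulfonyl)-3-phenyloxaziridine) on the face away from the auxiliary benzyl group would give the (2S)-2-hydroxy imide F5.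
- Benzyl 2,2,2-trichloroacetimidate with catalytic CF3SO3H would give the (2S)-2-benzyloxy imide F6, and the transamination of step 10 would convert F6 into 16.

**Step 10.** Most likely failure: attack of the aluminium amide at the ring carbonyl of the oxazolidinone, opening the auxiliary, because the exocyclic carbonyl is shielded by the alpha-branch.
- Fallback, from 15 back to 20: LiBH4 (THF/MeOH, 0 °C) would remove the auxiliary reductively to give (2S)-2-(benzyloxy)-3-(2-{2-[3-(benzyloxy)phenyl]ethyl}-4-methoxy-6-{[(trifluoromethyl)sulfonyl]oxy}phenyl)propan-1-ol F7.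
- Dess–Martin periodinane would give the (2S)-2-(benzyloxy)propanal F8.
- Addition of 19 at −78 °C would give (2S)-2-(benzyloxy)-1-[4-(benzyloxy)-3,5-dimethoxyphenyl]-3-(2-{2-[3-(benzyloxy)phenyl]ethyl}-4-methoxy-6-{[(trifluoromethyl)sulfonyl]oxy}phenyl)propan-1-ol F9 as a mixture of C1 epimers, which does not matter.
- A second Dess–Martin oxidation would give 20.

**Step 13.** Most likely failure: poor facial selectivity if zinc chelation to the alpha-benzyloxy oxygen is incomplete, for example through competing coordination to the ring B methoxy groups or slow reduction of the electron-rich aryl ketone.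
- Fallback, from 20 back to 21: catalyst control replaces substrate control, using Noyori–Ikariya transfer hydrogenation with RuCl(p-cymene)[(S,S)-TsDPEN] in HCO2H/Et3N.
- By the usual model, in which the aryl group of the ketone lies next to the arene ligand, the (S,S)-configured catalyst should deliver hydride to the face that gives the (1R) carbinol. No new compound is made (F0).

**Step 15.** Most likely failure: over-reduction by hydrogenolysis of the C2–O1 bond once the ring B phenol is free, or incomplete cleavage of the secondary benzyl ether at C3.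
- Fallback, from 22 back to 23: Lewis-acid debenzylation with a cation scavenger (BCl3, pentamethylbenzene, CH2Cl2, −78 °C) would remove all three benzyl groups without hydrogen and spare the methyl ethers at that temperature.
- Any reversible opening of C2–O1 would be expected to re-close to the favoured trans isomer. No new compound is made (F0).

## Further compounds

F1 | step 14 | 2-[(2S,3R)-2-(benzyloxy)-3-[4-(benzyloxy)-3,5-dimethoxyphenyl]-3-hydroxypropyl]-3-{2-[3-(benzyloxy)phenyl]ethyl}-5-methoxyphenol | O[C@H](c1cc(OC)c(OCc2ccccc2)c(OC)c1)[C@@H](OCc1ccccc1)Cc1c(O)cc(OC)cc1CCc1cccc(OCc2ccccc2)c1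
F2 | step 9 | tert-butyl 3-(2-{2-[3-(benzyloxy)phenyl]ethyl}-4-methoxy-6-{[(trifluoromethyl)sulfonyl]oxy}phenyl)propanoate | CC(C)(C)OC(=O)CCc1c(OS(=O)(=O)C(F)(F)F)cc(OC)cc1CCc1cccc(OCc2ccccc2)c1
F3 | step 9 | 3-(2-{2-[3-(benzyloxy)phenyl]ethyl}-4-methoxy-6-{[(trifluoromethyl)sulfonyl]oxy}phenyl)propanoic acid | OC(=O)CCc1c(OS(=O)(=O)C(F)(F)F)cc(OC)cc1CCc1cccc(OCc2ccccc2)c1
F4 | step 9 | (S)-4-benzyl-3-[3-(2-{2-[3-(benzyloxy)phenyl]ethyl}-4-methoxy-6-{[(trifluoromethyl)sulfonyl]oxy}phenyl)propanoyl]-1,3-oxazolidin-2-one | O=C1OC[C@H](Cc2ccccc2)N1C(=O)CCc1c(OS(=O)(=O)C(F)(F)F)cc(OC)cc1CCc1cccc(OCc2ccccc2)c1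
F5 | step 9 | (S)-4-benzyl-3-[(2S)-3-(2-{2-[3-(benzyloxy)phenyl]ethyl}-4-methoxy-6-{[(trifluoromethyl)sulfonyl]oxy}phenyl)-2-hydroxypropanoyl]-1,3-oxazolidin-2-one | O=C1OC[C@H](Cc2ccccc2)N1C(=O)[C@@H](O)Cc1c(OS(=O)(=O)C(F)(F)F)cc(OC)cc1CCc1cccc(OCc2ccccc2)c1
F6 | step 9 | (S)-4-benzyl-3-[(2S)-2-(benzyloxy)-3-(2-{2-[3-(benzyloxy)phenyl]ethyl}-4-methoxy-6-{[(trifluoromethyl)sulfonyl]oxy}phenyl)propanoyl]-1,3-oxazolidin-2-one | O=C1OC[C@H](Cc2ccccc2)N1C(=O)[C@@H](OCc1ccccc1)Cc1c(OS(=O)(=O)C(F)(F)F)cc(OC)cc1CCc1cccc(OCc2ccccc2)c1
F7 | step 10 | (2S)-2-(benzyloxy)-3-(2-{2-[3-(benzyloxy)phenyl]ethyl}-4-methoxy-6-{[(trifluoromethyl)sulfonyl]oxy}phenyl)propan-1-ol | OC[C@@H](OCc1ccccc1)Cc1c(OS(=O)(=O)C(F)(F)F)cc(OC)cc1CCc1cccc(OCc2ccccc2)c1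
F8 | step 10 | (2S)-2-(benzyloxy)-3-(2-{2-[3-(benzyloxy)phenyl]ethyl}-4-methoxy-6-{[(trifluoromethyl)sulfonyl]oxy}phenyl)propanal | O=C[C@@H](OCc1ccccc1)Cc1c(OS(=O)(=O)C(F)(F)F)cc(OC)cc1CCc1cccc(OCc2ccccc2)c1
F9 | step 10 | (2S)-2-(benzyloxy)-1-[4-(benzyloxy)-3,5-dimethoxyphenyl]-3-(2-{2-[3-(benzyloxy)phenyl]ethyl}-4-methoxy-6-{[(trifluoromethyl)sulfonyl]oxy}phenyl)propan-1-ol, mixture of C1 epimers | OC(c1cc(OC)c(OCc2ccccc2)c(OC)c1)[C@@H](OCc1ccccc1)Cc1c(OS(=O)(=O)C(F)(F)F)cc(OC)cc1CCc1cccc(OCc2ccccc2)c1
F0 | step 13 | none | none
F0 | step 15 | none | none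
A1 | alternative 1 | 5-{2-[3-(benzyloxy)phenyl]ethyl}-7-hydroxy-2,2-dimethyl-4H-1,3-benzodioxin-4-one | CC1(C)OC(=O)c2c(CCc3cccc(OCc4ccccc4)c3)cc(O)cc2O1
A2 | alternative 1 | 6-{6-[3-(benzyloxy)phenyl]-2,4-dioxohexyl}-2,2-dimethyl-4H-1,3-dioxin-4-one | CC1(C)OC(=O)C=C(CC(=O)CC(=O)CCc2cccc(OCc3ccccc3)c2)O1
A3 | alternative 2 | 4-[(2S,3S)-5-{2-[3-(benzyloxy)phenyl]ethyl}-7-methoxy-3-(4,4,5,5-tetramethyl-1,3,2-dioxaborolan-2-yl)-3,4-dihydro-2H-chromen-2-yl]-2,6-dimethoxyphenol (2,3-trans) | COc1cc(CCc2cccc(OCc3ccccc3)c2)c2c(c1)O[C@H](c1cc(OC)c(O)c(OC)c1)[C@@H](B1OC(C)(C)C(C)(C)O1)C2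
A4 | alternative 2 | 3-{2-[3-(benzyloxy)phenyl]ethyl}-2-(hydroxymethyl)-5-methoxyphenol | OCc1c(O)cc(OC)cc1CCc1cccc(OCc2ccccc2)c1
A5 | alternative 2 | 2,6-dimethoxy-4-[(E)-2-(4,4,5,5-tetramethyl-1,3,2-dioxaborolan-2-yl)ethenyl]phenol | COc1cc(/C=C/B2OC(C)(C)C(C)(C)O2)cc(OC)c1O
A6 | alternative 3 | 4-[(2R,3S)-5-{2-[3-(benzyloxy)phenyl]ethyl}-3-hydroxy-7-methoxy-3,4-dihydro-2H-chromen-2-yl]-2,6-dimethoxyphenyl methanesulfonate | COc1cc(CCc2cccc(OCc3ccccc3)c2)c2c(c1)O[C@H](c1cc(OC)c(OS(C)(=O)=O)c(OC)c1)[C@@H](O)C2
A7 | alternative 3 | 4-[(R)-(3-{2-[3-(benzyloxy)phenyl]ethyl}-5-methoxyphenoxy)[(2S)-oxiran-2-yl]methyl]-2,6-dimethoxyphenyl methanesulfonate | COc1cc(CCc2cccc(OCc3ccccc3)c2)cc(c1)O[C@H](c1cc(OC)c(OS(C)(=O)=O)c(OC)c1)[C@@H]1CO1
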